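All runs were computed with made-up constants; noise was put on by code.

South-west lost more Z between its first and last readings than north did, 19 percentage points against 2.8 points, so the meeting opened on what ends the chain.

| flask | Z | L | temperature | remark | time |
|---|---|---|---|---|---|
| south-west | 0.015 M | 0.73 mM | 32 °C | run made earlier |  |
| north | 0.058 M | 0.73 mM | 49 °C | run made earlier |  |
| grey | 0.029 M | 0.73 mM | 40 °C |  | 30 min |
| violet | 0.029 M | 0.73 mM | 25 °C |  | 30 min |
| ochre | 0.029 M | 0.73 mM |  | at 55 °C until 15 min, from then on at 25 °C | 30 min |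
| blue | 0.029 M | 0.73 mM | 55 °C |  | 30 min |

| run | time / min | X / % | Z / % |
|---|---|---|---|
| south-west | 2.00 | 15.5 | 83.0 |
| south-west | 4.00 | 21.1 | 77.3 |
| south-west | 6.00 | 27.7 | 72.8 |
| south-west | 12.0 | 31.0 | 66.6 |
| south-west | 25.0 | 32.0 | 64.0 |
| north | 1.33 | 15.2 | 84.5 |
| north | 2.50 | 17.1 | 83.0 |
| north | 4.00 | 15.7 | 82.3 |
| north | 8.00 | 15.8 | 82.9 |
| north | 15.0 | 17.5 | 81.7 |

(standard deviation of a reading: 1 percentage point)

- on the list of suspects stand: L -> 2 Q; 2 E -> D; Z + Q -> E + X; X <-> J; Z + E -> X + E

* the flask that comes out highest in amount of X, in percent of the Z charged, or "all alike" when all lie within 1.5 percentage points (grey / violet / ochre / blue / all alike)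
* X at the end, in percent of the Z charged, grey
* X at the end, in percent of the Z charged, violet
* X at the end, in percent of the Z charged, ochre
* X at the end, in percent of the Z charged, blue

I argued for one quantity. Each L gives two Q, and each Q takes one Z, so the direct share of Z is twice c_L charged over c_Z charged. The chain term is the logarithm of what the direct share leaves, divided by the Z at the end. With the curve replaced by its mean, it is roughly a propagation constant times mean c_E times the burn time of L. With E lost in pairs, the usual quasi-steady state makes mean c_E go as the root of c_L charged, and for L lost first-order the burn time does not depend on the charges. So in this reckoning, at fixed temperature, the chain term ignores c_Z and follows that root.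

South-west, direct share 9.73%, reads 0.344. North reads 0.177, which is less than south-west. A straight line of its logarithm against temperature gives violet 0.452, the chain term at fixed c_L.

With direct share 5.03%, violet should keep Z at 60.4%, grey at 73.9% and blue at 82.6%. Taking the share against mean Z instead of charged Z moves violet by 0.79 points, which is below the scatter. South-west's missing 4 points, read as J, puts violet's X near 35.6%. North's Z moved 2.8 points after 1.33 min, so I took ochre's cooled half to add little to blue.

The forecast, made apart from this reckoning, named violet highest: grey 25%, violet 36%, ochre 17%, blue 17%. Its ground was that “The plateaus show the chain dies with the initiator”. My figures for grey and blue are of Z, and its figures are of X.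

The flasks gave violet highest: grey 23.0%, violet 35.0%, ochre 15.7%, blue 16.1%.

    L → 2 Q (k = 0.190 min⁻¹, Ea = 84.0 kJ mol⁻¹)
    2 E → D (k = 5.80 × 10⁸ M⁻¹ s⁻¹, Ea = 11.0 kJ mol⁻¹)
    Z + Q → E + X (k = 3.80 × 10⁵ M⁻¹ s⁻¹, Ea = 15.0 kJ mol⁻¹)
    X ⇌ J (K = 0.150, k = 0.00480 min⁻¹, Ea = 92.0 kJ mol⁻¹, ΔH = −16.0 kJ mol⁻¹)
    Z + E → X + E, rate k5*[E]*[Z] (k = 11000 M⁻¹ s⁻¹, Ea = 16.0 kJ mol⁻¹)
    (constants at 25 °C)

Violet's Z of 62.3% at 30.0 min gives a chain term of 0.422, against the 0.452 carried. The neighbour is violet with c_L raised to 0.0029 M, 0.100 equiv of Z. Its direct share is 20.0%, and the root rule lifts the chain term to 0.902, so Z should stand at 32.5%. The neighbour ended with Z at 31.9%, J at 5.08% and X at 63.0%.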